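(All runs are calculated with made-up constants.)

In the west run, at 1.33 min, substrate stands at 43 % and product at 7 %, so the other 50.0 % sits as adduct. With the bound reagent counted off, that reads as a binding constant of 22.9 L mol⁻¹. Product at 15.0 min, set against the mean adduct of the first and last readings, reads as a rate constant of 0.0691 min⁻¹. Both are readings and carry the scatter.

| setting | west | south-west | Wednesday's | Friday's | Tuesday's | Monday's |
|---|---|---|---|---|---|---|
| substrate | 0.016 M | 0.16 M | 0.20 M | 0.10 M | 0.050 M | 0.025 M |
| reagent | 0.060 M | 0.060 M | 0.0600 M | 0.0600 M | 0.0600 M | 0.0600 M |
| remark | run made earlier | run made earlier |  |  |  |  |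
| time |  |  | 20 min | 20 min | 20 min | 20 min |

| run | time / min | product / % | substrate / % |
|---|---|---|---|
| west | 1.33 | 7 | 43 |
| west | 4.00 | 16 | 41 |
| west | 6.00 | 18 | 38 |
| west | 10.0 | 30 | 33 |
| west | 15.0 | 42 | 27 |
| south-west | 3.00 | 6 | 71 |
| south-west | 6.00 | 12 | 72 |
| south-west | 8.00 | 14 | 72 |
| south-west | 12.0 | 15 | 68 |
| south-west | 15.0 | 19 | 67 |

(standard deviation of a reading: 1.5 percentage points)

- product is meant together with its crystals
- solid, in amounts per volume of the solution: crystals
- the analysis behind the earlier runs scatters by 1.5 percentage points, standard deviation
- steps thought possible: adduct -> product; substrate + reagent <-> adduct; crystals <-> product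

* the flasks put in order of amount of product, in percent of the substrate charged, best first, at 20 min (Wednesday's / Friday's / Tuesday's / Monday's)
* the same order at 80 min (Wednesday's / Friday's / Tuesday's / Monday's)
* the amount of product, in percent of the substrate charged of the flask you put first, at 20 min
* the amount of product, in percent of the substrate charged of the flask you put last, at 20 min

I count turnovers. The turnover count of a flask is rate constant times time times the share of the scarcer partner (the limiting reagent) held as adduct, with the other partner taken at its charge less half the scarcer charge: for Wednesday's, 1.10. The yield is the ceiling, scarcer charge over substrate charge, times one minus e to the minus count.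

Time multiplies the count directly. Substrate pulls two ways. Lowering it raises the ceiling, from 30.0 % in Wednesday's to 60.0 % in Friday's, and then substrate becomes the scarcer partner. But in Friday's it thins the partner that binds, so the count falls to 0.851. In Tuesday's the partner that binds is reagent, and the count is 0.614. Monday's, with less substrate, takes more reagent as that partner, so there the count rises again, to 0.720. Reagent, the same in the four, enters Wednesday's through its ceiling and Monday's through its share. So I reckon 20.0 %, 34.4 %, 45.9 % and 51.3 % at 20 min, in that order from Wednesday's to Monday's. At 80 min the counts are multiplied by 4.00, and Monday's stays ahead of Tuesday's.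

The forecast puts Monday's > Tuesday's > Friday's > Wednesday's at 20 min and Monday's > Tuesday's > Friday's > Wednesday's at 80 min, with 51 % first and 20 % last, and says “reagent caps Wednesday at 30% and Friday at 60%”.

The flasks give Monday's > Tuesday's > Friday's > Wednesday's, with 51.1 % and 20.1 %, and Monday's > Tuesday's > Friday's > Wednesday's later.

    adduct → product (k = 0.0717 min⁻¹)
    substrate + reagent ⇌ adduct (K = 23.0 L mol⁻¹, k = 156 L mol⁻¹ min⁻¹)
    crystals ⇌ product, rate k3*(cs3 - [product]) while solid is left; crystals form when [product] > cs3 (solubility = 5.50 mM, k = 10.3 min⁻¹)

Wednesday's count of 1.10 is the greatest of the four, yet its product is the lowest. The consumption of reagent is the largest single effect there: with reagent held at its charge, Wednesday's gives 56.3 % instead of 20.1 %, which is 45 % of what is missing.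

A neighbour of Monday's charged with 0.015 M of reagent has reagent as its scarcer partner, a ceiling of 60.0 % and a count of 0.395, so I reckon 19.6 %. That neighbour gives 20.8 %.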